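**Assumption:** cembrane numbering is used only as atom labels (C1 = lactone β‑carbon, C13 = CH–OAc, C14 = lactone CH–O, C15–C17 = α‑methylene lactone carbons). The target SMILES corresponds to (1S,3S,4S,7E,11E,13S,14S). The L‑fructose‑derived (ent) Shi ketone is taken as available.

## Retrosynthetic overview

1. The 14‑membered ring is closed last by ring‑closing metathesis at C7=C8 of a seco‑diene (terminal vinyl + isopropenyl). The α‑methylene group is unmasked just before from a Mannich base.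
2. C13–OAc comes from Felkin–Anh reduction of a C13 enone. The enone is made by Nozaki–Hiyama–Kishi coupling (C12–C13) of a lactone aldehyde with an (E)‑vinyl iodide (C8–C12), then oxidation.
3. The 3,4‑epoxide (second ring) comes from Shi epoxidation of the only trisubstituted olefin present at that stage. That olefin is made by Negishi coupling (C2–C3) of a lactone CH2ZnI with an (E)‑vinyl iodide (C3–C7).
4. The γ‑lactone (first ring, C14) comes from (S)‑5‑(hydroxymethyl)butenolide. C1 is set by trans photochemical hydroxymethylation.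

## Fragment A: C3–C7 vinyl iodide

**Step 1**
Reactants: 1, 4‑pentyn‑1‑ol
Product: 2, (E)‑5‑iodo‑4‑methylpent‑4‑en‑1‑ol
Conditions: Me3Al (3 equiv), Cp2ZrCl2 (0.25 equiv), CH2Cl2, 0 °C → rt; then I2, THF, −30 → 0 °C
Reagents that add atoms: trimethylaluminium, C[Al](C)C (CH3); iodine, II (I)
Why: Negishi Zr‑catalysed carboalumination adds Me–Al syn across the terminal alkyne (Me on the internal carbon), and iodinolysis with retention gives only the (E)‑iodide.

**Step 2**
Reactants: 2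
Product: 3, (E)‑5‑iodo‑4‑methylpent‑4‑enal
Conditions: Dess–Martin periodinane, NaHCO3, CH2Cl2, 0 °C → rt
Reagents that add atoms: none
Why: Dess–Martin oxidation of the primary alcohol; the vinyl iodide is inert.

**Step 3**
Reactants: 3
Product: 4, (E)‑1‑iodo‑2‑methylhexa‑1,5‑diene
Conditions: Ph3PCH3Br, KHMDS, THF, −78 → 0 °C
Reagents that add atoms: methyltriphenylphosphonium bromide, C[P+](c1ccccc1)(c1ccccc1)c1ccccc1.[Br-] (CH2)
Why: Wittig methylenation of the aldehyde; the vinyl iodide geometry is untouched.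

## Fragment B: C8–C12 vinyl iodide

**Step 4**
Reactants: 5, ethyl acetoacetate; 6, 1‑bromo‑2‑butyne
Product: 7, ethyl 2‑acetylhex‑4‑ynoate
Conditions: K2CO3, acetone, reflux
Reagents that add atoms: none
Why: acetoacetic ester alkylation (SN2 at the propargylic bromide).

**Step 5**
Reactants: 7
Product: 8, hept‑5‑yn‑2‑one
Conditions: 10% aq. NaOH, rt; then 2 M H2SO4, 70 °C
Reagents that add atoms: none
Why: saponification and decarboxylation of the β‑keto ester (ketonic cleavage).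

**Step 6**
Reactants: 8
Product: 9, 2‑methylhept‑1‑en‑5‑yne
Conditions: Ph3PCH3Br, KOt‑Bu, Et2O, 0 °C → rt (distil)
Reagents that add atoms: methyltriphenylphosphonium bromide, C[P+](c1ccccc1)(c1ccccc1)c1ccccc1.[Br-] (CH2)
Why: Wittig methylenation of the methyl ketone gives the isopropenyl terminus (future C8).

**Step 7**
Reactants: 9
Product: 10, (E)‑6‑iodo‑2‑methylhepta‑1,5‑diene
Conditions: Cp2Zr(H)Cl (1.15 equiv), THF, rt → 40 °C; then I2, 0 °C
Reagents that add atoms: iodine, II (I)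
Why: Schwartz hydrozirconation adds H–Zr syn to the 2‑alkyne, with Zr equilibrating to the methyl‑bearing carbon, and iodinolysis with retention gives the (E)‑2‑iodoalkene; the 1,1‑disubstituted alkene reacts much more slowly.

## Main line: lactone core, couplings and ring closure

**Step 8**
Reactants: 11, (S)‑5‑(hydroxymethyl)furan‑2(5H)‑one
Product: 12, (S)‑5‑[(triethylsilyloxy)methyl]furan‑2(5H)‑one
Conditions: TESCl, imidazole, CH2Cl2, 0 °C
Reagents that add atoms: chlorotriethylsilane, CC[Si](Cl)(CC)CC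
Why: silylation of the primary alcohol; the chiral‑pool centre becomes C14.

**Step 9**
Reactants: 12
Product: 13, (4R,5S)‑4‑(hydroxymethyl)‑5‑[(triethylsilyloxy)methyl]dihydrofuran‑2(3H)‑one
Conditions: MeOH (solvent, degassed), benzophenone (0.2 equiv), hν (350 nm), rt
Reagents that add atoms: methanol, CO (CH2OH)
Why: benzophenone‑sensitised radical conjugate addition of •CH2OH to the butenolide β‑carbon occurs anti to the C5 substituent, giving the trans lactone and setting C1.

**Step 10**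
Reactants: 13
Product: 14, (4S,5S)‑4‑(iodomethyl)‑5‑[(triethylsilyloxy)methyl]dihydrofuran‑2(3H)‑one
Conditions: I2, PPh3, imidazole, CH2Cl2, 0 °C → rt
Reagents that add atoms: iodine, II (I)
Why: Appel‑type iodination of the primary alcohol; the descriptor changes only through CIP priority, and the imidazole buffer keeps the TES ether intact.

**Step 11**
Reactants: 14; 4
Product: 15, (4S,5S)‑4‑[(2E)‑3‑methylhepta‑2,6‑dien‑1‑yl]‑5‑[(triethylsilyloxy)methyl]dihydrofuran‑2(3H)‑one
Conditions: Zn dust (TMSCl/BrCH2CH2Br‑activated), DMF, rt; then 4, Pd2(dba)3 (2.5 mol %), SPhos (10 mol %), rt → 40 °C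
Reagents that add atoms: none
Why: Negishi sp3–sp2 coupling of the lactone‑tolerant alkylzinc iodide with the alkenyl iodide forms C2–C3 with retention of the E geometry.

**Step 12**
Reactants: 15
Product: 16, (4S,5S)‑4‑{[(2S,3S)‑3‑(but‑3‑en‑1‑yl)‑3‑methyloxiran‑2‑yl]methyl}‑5‑[(triethylsilyloxy)methyl]dihydrofuran‑2(3H)‑one
Conditions: ent‑Shi ketone (L‑fructose‑derived, 0.3 equiv), Oxone, K2CO3, Bu4NHSO4, MeCN–DMM/aq. borate–EDTA buffer (pH 10.5), 0 °C
Reagents that add atoms: Oxone (potassium peroxymonosulfate), [K+].[O-]S(=O)(=O)OO (O)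
Why: Shi asymmetric epoxidation; the dioxirane attacks only the electron‑rich trisubstituted olefin (terminal vinyl untouched), and the L‑ketone gives the (3S,4S) epoxide under reagent control (the D‑ketone gives R,R for this olefin class).

**Step 13**
Reactants: 16
Product: 17, (3R,4S,5S)‑3‑[(dimethylamino)methyl]‑4‑{[(2S,3S)‑3‑(but‑3‑en‑1‑yl)‑3‑methyloxiran‑2‑yl]methyl}‑5‑[(triethylsilyloxy)methyl]dihydrofuran‑2(3H)‑one
Conditions: LDA (1.1 equiv), THF, −78 °C; then CH2=NMe2+ I−, −78 → 0 °C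
Reagents that add atoms: Eschenmoser's salt, C=[N+](C)C.[I-] (CH2NMe2)
Why: Mannich alkylation of the lactone enolate trans to the C4 substituent installs a masked α‑methylene group; the new C3 centre is temporary.

**Step 14**
Reactants: 17
Product: 18, (2S,3S,4R)‑4‑[(dimethylamino)methyl]‑3‑{[(2S,3S)‑3‑(but‑3‑en‑1‑yl)‑3‑methyloxiran‑2‑yl]methyl}‑5‑oxotetrahydrofuran‑2‑carbaldehyde
Conditions: (COCl)2 (4 equiv), DMSO (8 equiv), CH2Cl2, −78 → −40 °C; then i‑Pr2NEt, −78 → 0 °C; used crude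
Reagents that add atoms: none
Why: Swern conditions cleave the primary TES ether and oxidise it to the aldehyde in one pot; cold work‑up limits C14 epimerisation, and trans is the thermodynamic isomer in any case.

**Step 15**
Reactants: 18; 10 (2 equiv)
Product: 19, (3R,4S,5S)‑3‑[(dimethylamino)methyl]‑4‑{[(2S,3S)‑3‑(but‑3‑en‑1‑yl)‑3‑methyloxiran‑2‑yl]methyl}‑5‑[(2E)‑1‑hydroxy‑2,6‑dimethylhepta‑2,6‑dien‑1‑yl]dihydrofuran‑2(3H)‑one (C13 epimers)
Conditions: CrCl2 (6 equiv), NiCl2 (2 mol %), DMSO, rt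
Reagents that add atoms: none
Why: Nozaki–Hiyama–Kishi alkenylation forms C12–C13 with retention of olefin geometry and tolerates the lactone, epoxide and amine; the Felkin (13R) epimer should predominate, and both epimers are carried on.

**Step 16**
Reactants: 19
Product: 20, (3R,4S,5S)‑3‑[(dimethylamino)methyl]‑4‑{[(2S,3S)‑3‑(but‑3‑en‑1‑yl)‑3‑methyloxiran‑2‑yl]methyl}‑5‑[(2E)‑2,6‑dimethylhepta‑2,6‑dienoyl]dihydrofuran‑2(3H)‑one
Conditions: Dess–Martin periodinane, NaHCO3, CH2Cl2, 0 °C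
Reagents that add atoms: none
Why: Dess–Martin oxidation converges both C13 epimers to one enone.

**Step 17**
Reactants: 20
Product: 21, (3R,4S,5S)‑3‑[(dimethylamino)methyl]‑4‑{[(2S,3S)‑3‑(but‑3‑en‑1‑yl)‑3‑methyloxiran‑2‑yl]methyl}‑5‑[(1S,2E)‑1‑hydroxy‑2,6‑dimethylhepta‑2,6‑dien‑1‑yl]dihydrofuran‑2(3H)‑one
Conditions: L‑Selectride (1.1 equiv), THF, −78 °C; NH4Cl quench at −78 °C
Reagents that add atoms: none
Why: Felkin–Anh (polar) 1,2‑reduction, with hydride delivered anti to the C14–O bond, gives the 13,14‑syn (13S) alcohol.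

**Step 18**
Reactants: 21
Product: 22, (3R,4S,5S)‑5‑[(1S,2E)‑1‑acetoxy‑2,6‑dimethylhepta‑2,6‑dien‑1‑yl]‑3‑[(dimethylamino)methyl]‑4‑{[(2S,3S)‑3‑(but‑3‑en‑1‑yl)‑3‑methyloxiran‑2‑yl]methyl}dihydrofuran‑2(3H)‑one
Conditions: Ac2O, pyridine, DMAP (cat.), CH2Cl2, 0 °C → rt
Reagents that add atoms: acetic anhydride, CC(=O)OC(C)=O
Why: acetylation of the secondary allylic alcohol with retention; the tertiary amine is not acylated.

**Step 19**
Reactants: 22
Product: 23, (4S,5S)‑5‑[(1S,2E)‑1‑acetoxy‑2,6‑dimethylhepta‑2,6‑dien‑1‑yl]‑4‑{[(2S,3S)‑3‑(but‑3‑en‑1‑yl)‑3‑methyloxiran‑2‑yl]methyl}‑3‑methylenedihydrofuran‑2(3H)‑one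
Conditions: MeI (10 equiv), THF, rt; then sat. aq. NaHCO3/EtOAc, rt
Reagents that add atoms: none
Why: N‑quaternisation and mild‑base E1cB elimination of trimethylamine unmasks the α‑methylene lactone without touching the acetate or epoxide.

**Step 20**
Reactants: 23
Product: 24, target
Conditions: Grubbs II (15 mol %), 2,6‑dichloro‑1,4‑benzoquinone (30 mol %), toluene (0.5 mM), 80 °C
Reagents that add atoms: none
Why: ring‑closing metathesis between the terminal vinyl and isopropenyl groups (loss of ethylene) closes the 14‑membered ring at the trisubstituted C7=C8 olefin; the E isomer (natural ring) is expected to be favoured, and the quinone suppresses Ru–H isomerisation of the exo‑methylene.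

## Compound list

1 | 4‑pentyn‑1‑ol | C#CCCCO | starting material
2 | (E)‑5‑iodo‑4‑methylpent‑4‑en‑1‑ol | OCCC/C(C)=C/I | intermediate
3 | (E)‑5‑iodo‑4‑methylpent‑4‑enal | O=CCC/C(C)=C/I | intermediate
4 | (E)‑1‑iodo‑2‑methylhexa‑1,5‑diene | C=CCC/C(C)=C/I | intermediate
5 | ethyl acetoacetate | CCOC(=O)CC(C)=O | starting material
6 | 1‑bromo‑2‑butyne | CC#CCBr | starting material
7 | ethyl 2‑acetylhex‑4‑ynoate | CCOC(=O)C(CC#CC)C(C)=O | intermediate
8 | hept‑5‑yn‑2‑one | CC#CCCC(C)=O | intermediate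
9 | 2‑methylhept‑1‑en‑5‑yne | C=C(C)CCC#CC | intermediate
10 | (E)‑6‑iodo‑2‑methylhepta‑1,5‑diene | C=C(C)CC/C=C(\C)I | intermediate
11 | (S)‑5‑(hydroxymethyl)furan‑2(5H)‑one | OC[C@H]1OC(=O)C=C1 | starting material
12 | (S)‑5‑[(triethylsilyloxy)methyl]furan‑2(5H)‑one | CC[Si](CC)(CC)OC[C@H]1OC(=O)C=C1 | intermediate
13 | (4R,5S)‑4‑(hydroxymethyl)‑5‑[(triethylsilyloxy)methyl]dihydrofuran‑2(3H)‑one | C1C(=O)O[C@H](CO[Si](CC)(CC)CC)[C@H]1CO | intermediate
14 | (4S,5S)‑4‑(iodomethyl)‑5‑[(triethylsilyloxy)methyl]dihydrofuran‑2(3H)‑one | C1C(=O)O[C@H](CO[Si](CC)(CC)CC)[C@H]1CI | intermediate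
15 | (4S,5S)‑4‑[(2E)‑3‑methylhepta‑2,6‑dien‑1‑yl]‑5‑[(triethylsilyloxy)methyl]dihydrofuran‑2(3H)‑one | C1C(=O)O[C@H](CO[Si](CC)(CC)CC)[C@H]1C/C=C(\C)CCC=C | intermediate
16 | (4S,5S)‑4‑{[(2S,3S)‑3‑(but‑3‑en‑1‑yl)‑3‑methyloxiran‑2‑yl]methyl}‑5‑[(triethylsilyloxy)methyl]dihydrofuran‑2(3H)‑one | C1C(=O)O[C@H](CO[Si](CC)(CC)CC)[C@H]1C[C@@H]1O[C@@]1(C)CCC=C | intermediate
17 | (3R,4S,5S)‑3‑[(dimethylamino)methyl] derivative of 16 | CN(C)C[C@@H]1C(=O)O[C@H](CO[Si](CC)(CC)CC)[C@H]1C[C@@H]1O[C@@]1(C)CCC=C | intermediate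
18 | (2S,3S,4R)‑4‑[(dimethylamino)methyl]‑3‑{[(2S,3S)‑3‑(but‑3‑en‑1‑yl)‑3‑methyloxiran‑2‑yl]methyl}‑5‑oxotetrahydrofuran‑2‑carbaldehyde | CN(C)C[C@@H]1C(=O)O[C@H](C=O)[C@H]1C[C@@H]1O[C@@]1(C)CCC=C | intermediate
19 | C13‑epimeric allylic alcohols (5‑[(2E)‑1‑hydroxy‑2,6‑dimethylhepta‑2,6‑dien‑1‑yl] lactone) | CN(C)C[C@@H]1C(=O)O[C@H](C(O)/C(C)=C/CCC(C)=C)[C@H]1C[C@@H]1O[C@@]1(C)CCC=C | intermediate
20 | C13 enone (5‑[(2E)‑2,6‑dimethylhepta‑2,6‑dienoyl] lactone) | CN(C)C[C@@H]1C(=O)O[C@H](C(=O)/C(C)=C/CCC(C)=C)[C@H]1C[C@@H]1O[C@@]1(C)CCC=C | intermediate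
21 | (13S)‑alcohol (5‑[(1S,2E)‑1‑hydroxy‑2,6‑dimethylhepta‑2,6‑dien‑1‑yl] lactone) | CN(C)C[C@@H]1C(=O)O[C@H]([C@@H](O)/C(C)=C/CCC(C)=C)[C@H]1C[C@@H]1O[C@@]1(C)CCC=C | intermediate
22 | (13S)‑acetate of 21 | CN(C)C[C@@H]1C(=O)O[C@H]([C@@H](OC(C)=O)/C(C)=C/CCC(C)=C)[C@H]1C[C@@H]1O[C@@]1(C)CCC=C | intermediate
23 | seco‑diene α‑methylene lactone, (4S,5S)‑5‑[(1S,2E)‑1‑acetoxy‑2,6‑dimethylhepta‑2,6‑dien‑1‑yl]‑4‑{[(2S,3S)‑3‑(but‑3‑en‑1‑yl)‑3‑methyloxiran‑2‑yl]methyl}‑3‑methylenedihydrofuran‑2(3H)‑one | C=C1C(=O)O[C@H]([C@@H](OC(C)=O)/C(C)=C/CCC(C)=C)[C@H]1C[C@@H]1O[C@@]1(C)CCC=C | intermediate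
24 | target | C=C1C(=O)O[C@H]2[C@H]1C[C@@H]1O[C@@]1(C)CC/C=C(\C)CC/C=C(\C)[C@@H]2OC(C)=O | target

## Summary

Total step count: 20 (fragment A, 3; fragment B, 4; main line, 13).
Longest linear sequence: 13 steps (11 → 24, steps 8–20), which is 65% of the total.

Three steps most likely to fail, each with a fallback that changes the approach:

1. **Step 20 (RCM to a trisubstituted olefin in a 14‑membered ring; E/Z ratio and efficiency).** Fallback: build C7=C8 before ring closure with fixed E geometry, by Negishi coupling of a C6 alkylzinc with an (E)‑alkenyl iodide made by carboalumination. Then close the ring by intramolecular Nozaki–Hiyama–Kishi reaction of a C12 vinyl iodide onto the C13 aldehyde, followed by the same oxidation, Felkin reduction, acetylation and amine elimination.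

2. **Step 17 (substrate‑controlled Felkin reduction for 13S; possible 1,4‑reduction or lactone migration).** Fallback: omit the oxidation/reduction and separate the NHK epimers of 19. Acetylate the 13S epimer directly and convert the major Felkin 13R epimer to the same acetate 22 by Mitsunobu inversion (AcOH, DIAD, PPh3).

3. **Step 12 (Shi epoxidation; depends on the less common ent‑ketone, on diastereoselectivity, and on lactone stability at pH 10.5).** Fallback: set the epoxide by hydroxyl‑directed Sharpless epoxidation. Add an allyl cuprate trans to butenolide 12, cross‑metathesise with methacrolein, Luche‑reduce to the (E)‑2‑methylallylic alcohol, and epoxidise with Ti(Oi‑Pr)4/L‑(+)‑DET/TBHP to the (3S,4S) epoxide. Then displace the derived primary triflate with an allyl cuprate to install C6–C7; this also avoids the Negishi coupling.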